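## Structural features

The target 17 is a dibenzylbutane lignan in which two identical 3,4-dihydroxy-5-methoxyphenyl rings are joined, each through its C1 atom, by the open chain C7–C8–C8'–C7', with a methyl group (C9, C9') on each inner carbon. The only stereocentres are the neighbouring methines C8 and C8'; their (R,S) configuration with identical substituents makes 17 the achiral meso diastereomer, so only a relative configuration has to be secured. The fragile groups are the two free catechols, which air oxidises to ortho-quinones, fastest under base; they must stay masked until the last step, and the unmasking must spare the two aryl methyl ethers. The real difficulty is that the C8/C8' pair lies in a flexible hydrocarbon chain with no nearby functional group, so the meso isomer has to be told from the racemic one without any handle for acyclic stereocontrol, and a late separation of the two would be hard. The key step uses the fact that C8 and C8' each carry one benzylic neighbour (C7, C7') and one single-carbon substituent (C9, C9'): C7–C8–C8'–C7' can be drawn as four consecutive atoms of a cyclohexene in which C9 and C9' are the carbonyl carbons of a cis-fused anhydride. In such a ring a cis relation at C8/C8' is the meso relation of the opened chain, and ring formation by cycloaddition makes C7–C8 and C7'–C8' at once. The two further ring carbons that complete the six-membered ring do not belong to 17 and have to be cut out afterwards.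

## Logic of the disconnections

17 from 16. The four phenolic O–H bonds are traded for O–CH2Ph bonds. The cut is made here because free catechols would not survive base, hydride and oxidant, while one neutral hydrogenolysis frees all four at the end. The gain is a robust, chromatographable series of intermediates. The demand is that no earlier step cleaves an aryl benzyl ether and that the last step leaves both O–CH3 bonds alone.

16 from 15. One formyl carbon is put back on C7 and one on C7' (two C–C bonds). These carbons are the remnant of a ring C=C, and a formyl group on a benzylic carbon can be removed as CO. The gain is that the acyclic target becomes a 1,6-dicarbonyl compound, which is a cyclohexene in disguise. The demand is a twofold C–C cleavage at secondary benzylic carbons that must not pass through a C7=C8 olefin, since that would put C8 at risk.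

15 from 13, by way of 14. The two formyl carbons are rejoined as the C=C bond of a six-membered ring. This turns an open chain with two isolated stereocentres into a ring in which their relation is simply cis. The stereocentres at C7 and C7' are of no consequence because both end as CH2. The demand is a cleavage that stops at the aldehyde level and a product that is used before it enolises or cyclises.

13 from 12, 11 and 10. At C9 and C9' the C–H bonds are traded back for C–O bonds: sulfonate in 12, hydroxyl in 11, and the carbonyl level of a five-membered anhydride in 10. Methyl groups offer no retron, whereas the cis-fused anhydride on a cyclohexene is the retron of a cycloaddition. The gain is access to the key step. The demand is exhaustive deoxygenation of two crowded primary carbons without closure of a cyclic ether between the cis arms.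

10 from 8 and 9. C7–C8 and C7'–C8' are cut together. Both bonds link a benzylic carbon to a carbon that carries a carbonyl group, which is the diene-terminus-to-dienophile pattern. The gain is the largest of the route: one ring, two skeletal bonds and four stereocentres disappear, leaving a symmetric diene and a commodity dienophile. The demand is an (E,E) diene that can reach the s-cis geometry and a dienophile whose Z geometry cannot change; there is no regiochemical issue because both partners are symmetric.

8 from 5 and 7. The C=C bond between C7' and the adjacent inner diene carbon is cut. A benzylic phosphonate carbanion and a conjugated aldehyde give an E olefin reliably, and both halves come from the same aldehyde. A twofold olefination of a C2 dialdehyde would save one operation, but that reagent is handled as an aqueous oligomer and is poorly matched to the strong anhydrous base an electron-rich, non-stabilised benzylphosphonate needs. The stepwise union costs one step off the main line and leaves the longest linear sequence unchanged. The demand is E selectivity in the olefination.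

7 from 3 and 6. The C=C bond of the enal is cut. A stabilised formyl ylide adds two carbons to an aryl aldehyde with E geometry in one operation. The demand is that the product enal does not react a second time with 6.

5 from 4, and 4 from 3. The C7–P bond is cut, then the benzylic alcohol is taken back to the aldehyde. This gives the nucleophilic half from the same aldehyde that serves as the electrophilic half. The demand is C–P bond formation at an electron-rich benzylic carbon without self-alkylation.

3 from 1 and 2. The two O–CH2Ph bonds are cut, leading to a commercial catechol aldehyde that already carries the full oxygenation pattern of each ring of 17.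

## Other disconnections considered

Alternative 1: The cut removes every ring bond of both arenes, so each benzene ring is grown on a ready-made meso chain.
- Forward key step: twofold Michael–Claisen annulation of the meso bis-enone A2 with dimethyl malonate A3 (NaOMe, then hydrolysis and decarboxylation), closing two cyclohexane-1,3-dione rings to give A1.
- In its favour: C8 and C8' are installed once in an open-chain core and sit two atoms away from any reacting centre, so no stereocentre is created or endangered. The chemistry is classical ionic condensation with cheap reagents and no transition metal, and no atoms are built in only to be excised.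
- Against it here: A1 has the wrong oxidation level and oxygen pattern. Each ring would need a third oxygen at C2 of the dione, dehydrogenation to a 5-alkylpyrogallol, and mono-methylation of one of two equivalent outer hydroxyls beside a third. All of this is twofold, and the intermediates are more oxidation-prone than the catechols of 17.
- Comparison: on stereochemical security it is the equal of the chosen plan, arguably the better, since nothing stereogenic is made or destroyed. On mechanism it is equally dependable. On step and redox economy it is poorer, because the oxygenated arene that the chosen plan buys intact in 1 would have to be rebuilt twice.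

Alternative 2: The cut is at C8–C9 and C8'–C9', so the methyl carbons are inserted last.
- Forward key step: twofold Matteson homologation of the meso vicinal bis(pinacol boronate) A5 with the carbenoid generated in the flask from bromochloromethane A6 and n-BuLi. Each secondary carbon migrates from boron to carbon with retention, giving A4 without closing a ring.
- In its favour: the 1,2-metallate shift is stereospecific. A5 should come from syn-diboration of a Z-olefin, so the meso relation derives from an olefin geometry exactly as the chosen plan derives it from the Z geometry of 9; in stereochemical logic the two are equal. No ring is built and dismantled, so fewer skeletal bonds are made and broken, and the route would probably be shorter; here the alternative is the better plan.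
- Against it here: two adjacent secondary boronates must each form an ate complex with a thermally labile carbenoid, and under- or over-insertion on a symmetric substrate would give homologues differing by one CH2, which are hard to separate. A4 still carries two C–B bonds, and replacing boron by hydrogen on unactivated primary carbons is a demanding twofold operation. The methylenedioxy groups must later be opened beside aryl methyl ethers with a Lewis acid, which is less secure than hydrogenolysis of benzyl ethers.
- Comparison: better on atom and step economy, equal on stereochemical logic, weaker on the certainty of the endgame.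

Alternative 3: The cut is at both aryl–C7 bonds.
- Forward key step: twofold Negishi coupling of the bis(alkylzinc iodide) A8 with two molecules of the aryl bromide A9 under Pd(OAc)2 and SPhos, giving A7, which is the same compound as 16.
- In its favour: it is the most convergent plan and forms exactly the two bonds that tie the arenes to the chain. The stereocentres are β to zinc and never at a reacting carbon. A8 traces back in a few functional-group steps to a commercial meso C6 diacid, and the final hydrogenolysis is shared with the chosen route. The sequence would be roughly half as long; on step economy and convergence the alternative is clearly the better plan.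
- Against it here: the plan only carries stereochemistry and does not create it, so any racemic diastereomer in the pool material would travel to the end, where separation is hardest. A twofold sp3–sp2 coupling of a β-branched primary dizinc reagent invites protodezincation and mono-coupling. A9 is not reachable by direct bromination, because the position para to the central oxygen is the least activated one, and needs its own sequence.
- Comparison: the mechanism is a catalytic cycle between zerovalent and divalent palladium with β-hydride elimination as a built-in side path, against a single pericyclic event with no intermediates. On stereochemical security the two are equal provided the pool compound is diastereomerically pure. The chosen plan is longer, but it generates the meso pair itself from achiral commodity partners and fixes it at a crystalline ring stage (10).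

Key step: step 6

Remarks on the chemistry: Ar = 3,4-bis(benzyloxy)-5-methoxyphenyl, and C7, C8, C9 with their primed partners follow lignan numbering. Because 17 is meso, no absolute stereocontrol is planned. A reaction that occurs alike at both equivalent ends of a symmetric compound is written as one step, and neither its half-reacted stage nor short-lived species without independent existence (ylides, betaines, metal alkoxides, osmate esters) are numbered.

## Route

Step 1
Reactants: 1 5-hydroxyvanillin (3,4-dihydroxy-5-methoxybenzaldehyde); 2 benzyl bromide
Product: 3 3,4-bis(benzyloxy)-5-methoxybenzaldehyde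
Conditions: 2 (2.4 equiv), K2CO3 (3 equiv), DMF, 60 °C, N2
Reagents that add atoms: none
Why: Twofold Williamson ether synthesis; both phenoxides are alkylated by SN2 on 2, the aldehyde is inert, and exclusion of air prevents oxidation of the catecholate before it is capped.

Step 2
Reactants: 3 3,4-bis(benzyloxy)-5-methoxybenzaldehyde
Product: 4 [3,4-bis(benzyloxy)-5-methoxyphenyl]methanol
Conditions: NaBH4, MeOH/THF, 0 °C to rt
Reagents that add atoms: none
Why: Chemoselective borohydride reduction of an aryl aldehyde; benzyl and methyl ethers are untouched.

Step 3
Reactants: 4 [3,4-bis(benzyloxy)-5-methoxyphenyl]methanol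
Product: 5 diethyl {[3,4-bis(benzyloxy)-5-methoxyphenyl]methyl}phosphonate
Conditions: P(OEt)3 (3 equiv), ZnI2 (1.5 equiv), toluene, reflux
Reagents that add atoms: triethyl phosphite, CCOP(OCC)OCC
Why: One-flask Lewis-acid-mediated Michaelis–Arbuzov-type phosphonylation of a benzylic alcohol; the alcohol is taken up by the phosphite with loss of ethanol and ZnI2 promotes transfer of the benzyl group from oxygen to phosphorus, helped by the three alkoxy groups. This replaces a separate bromide step.

Step 4
Reactants: 3 3,4-bis(benzyloxy)-5-methoxybenzaldehyde; 6 (triphenylphosphoranylidene)acetaldehyde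
Product: 7 (2E)-3-[3,4-bis(benzyloxy)-5-methoxyphenyl]prop-2-enal
Conditions: 6 (1.0 equiv), 3 (1.1 equiv), toluene, 90 °C
Reagents that add atoms: none
Why: Wittig olefination with a stabilised formyl ylide should give the E enal; a slight excess of 3 keeps a second, vinylogous olefination of 7 low.

Step 5
Reactants: 5 diethyl {[3,4-bis(benzyloxy)-5-methoxyphenyl]methyl}phosphonate; 7 (2E)-3-[3,4-bis(benzyloxy)-5-methoxyphenyl]prop-2-enal
Product: 8 (1E,3E)-1,4-bis[3,4-bis(benzyloxy)-5-methoxyphenyl]buta-1,3-diene
Conditions: KOtBu (1.1 equiv), THF, 0 °C; then 7, 0 °C to rt
Reagents that add atoms: none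
Why: Horner–Wadsworth–Emmons olefination; the benzylic phosphonate carbanion adds reversibly to the enal carbonyl and elimination of diethyl phosphate gives the E olefin, so 8 should be (E,E). No stereocentre is formed.

Step 6
Reactants: 8 (1E,3E)-1,4-bis(Ar)buta-1,3-diene; 9 maleic anhydride
Product: 10 (3aR,4R,7S,7aS)-4,7-bis(Ar)-3a,4,7,7a-tetrahydro-2-benzofuran-1,3-dione (all-cis, meso)
Conditions: 9 (2 equiv), BHT (1 mol%), o-xylene, 130 °C, N2
Reagents that add atoms: none
Why: This is a concerted thermal [4+2] cycloaddition of normal electron demand between the HOMO of the s-cis conformer of the electron-rich diene 8 and the LUMO of 9; the closest known reaction type is the Diels–Alder reaction of (E,E)-1,4-diarylbuta-1,3-dienes with maleic anhydride. The cyclohexene ring is closed by intermolecular cycloaddition, both new σ-bonds (C7–C8 and C7'–C8') forming in the same step. C8 and C8' (ring positions 3a and 7a) become cis because the dienophile is a cyclic Z-alkene that adds suprafacially. C7 and C7' (positions 4 and 7) become mutually cis because both diene termini are E and the diene also reacts suprafacially. Their relation to the anhydride, with the aryl groups cis to it, is set by the endo transition state in which the carbonyl groups lie under the diene. The step needs no regioselectivity, since both partners are symmetric, and no facial or absolute selectivity, since 10 is meso; the one relation that matters later, cis at C8/C8', is fixed by the ring of 9 itself, so an exo by-product would do no harm. Any Z-containing isomer of 8 cannot reach the s-cis geometry and stays behind. BHT is added to suppress radical copolymerisation of the two π-partners.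

Step 7
Reactants: 10 all-cis anhydride adduct
Product: 11 [(1S,2R,3R,6S)-3,6-bis(Ar)cyclohex-4-ene-1,2-diyl]dimethanol (all-cis, meso)
Conditions: LiAlH4, THF, 0 °C to 50 °C
Reagents that add atoms: none
Why: LiAlH4 reduces the cyclic anhydride through the lactone stage to the diol; no bond to C8 or C8' is broken, so the cis relation set in step 6 is carried over.

Step 8
Reactants: 11 all-cis diol
Product: 12 [(1S,2R,3R,6S)-3,6-bis(Ar)cyclohex-4-ene-1,2-diyl]bis(methylene) dimethanesulfonate
Conditions: MsCl (3 equiv), Et3N, CH2Cl2, 0 °C
Reagents that add atoms: methanesulfonyl chloride, CS(=O)(=O)Cl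
Why: Sulfonylation of both primary alcohols through sulfene; low temperature and excess MsCl should let the second mesylation outrun intramolecular ether formation between the cis arms.

Step 9
Reactants: 12 all-cis dimesylate
Product: 13 (3R,4S,5R,6S)-3,6-bis(Ar)-4,5-dimethylcyclohex-1-ene (all-cis, meso)
Conditions: LiEt3BH (6 equiv), THF, 0 °C to 65 °C
Reagents that add atoms: none
Why: SN2 displacement of primary mesylates by the strongly nucleophilic hydride donor LiEt3BH (reductive deoxygenation); C8 and C8' are not reacting centres, so the cis-dimethyl relation is kept.

Step 10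
Reactants: 13 all-cis dimethylcyclohexene
Product: 15 (2S,3R,4S,5R)-2,5-bis(Ar)-3,4-dimethylhexanedial (meso), via ring cis-diol 14 (not isolated)
Conditions: OsO4 (3 mol%), NaIO4 (4 equiv), 2,6-lutidine (2 equiv), 1,4-dioxane/H2O (3:1), rt
Reagents that add atoms: osmium tetroxide, O=[Os](=O)(=O)=O; sodium periodate, [Na+].[O-]I(=O)(=O)=O
Why: Lemieux–Johnson oxidation; osmylation from the ring face opposite the four cis substituents should give diol 14, which periodate cleaves to the dialdehyde. 2,6-Lutidine buffers the medium against over-oxidation and aldol chemistry, the configuration at C7/C7' is irrelevant, and crude 15 is used at once.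

Step 11
Reactants: 15 meso dialdehyde
Product: 16 5,5'-[(2R,3S)-2,3-dimethylbutane-1,4-diyl]bis[1,2-bis(benzyloxy)-3-methoxybenzene] (meso)
Conditions: RhCl(PPh3)3 (2.4 equiv), degassed toluene, 110 °C
Reagents that add atoms: none
Why: Tsuji–Wilkinson decarbonylation; oxidative addition of each formyl C–H bond to monovalent rhodium, CO de-insertion and C–H reductive elimination replace CHO by H, so C7 and C7' become CH2 and the two template carbons leave as RhCl(CO)(PPh3)2. C8 and C8' are not touched, so the meso pair is retained.

Step 12
Reactants: 16 tetra-O-benzyl ether
Product: 17 target CNP0309596.2, 5,5'-[(2R,3S)-2,3-dimethylbutane-1,4-diyl]bis(3-methoxybenzene-1,2-diol) (meso)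
Conditions: H2 (1 atm), Pd/C (10 wt%), EtOAc/MeOH, rt; work-up under argon
Reagents that add atoms: none
Why: Heterogeneous hydrogenolysis of the four aryl benzyl ethers; aryl methyl ethers and the saturated chain are inert, and neutral, air-free conditions protect the liberated catechols.

## Compound list

1 | 5-hydroxyvanillin (3,4-dihydroxy-5-methoxybenzaldehyde) | COc1cc(C=O)cc(O)c1O | starting material
2 | benzyl bromide | BrCc1ccccc1 | starting material
3 | 3,4-bis(benzyloxy)-5-methoxybenzaldehyde | COc1cc(C=O)cc(OCc2ccccc2)c1OCc1ccccc1 | intermediate
4 | [3,4-bis(benzyloxy)-5-methoxyphenyl]methanol | COc1cc(CO)cc(OCc2ccccc2)c1OCc1ccccc1 | intermediate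
5 | diethyl {[3,4-bis(benzyloxy)-5-methoxyphenyl]methyl}phosphonate | CCOP(=O)(Cc1cc(OC)c(OCc2ccccc2)c(OCc2ccccc2)c1)OCC | intermediate
6 | (triphenylphosphoranylidene)acetaldehyde | O=CC=P(c1ccccc1)(c1ccccc1)c1ccccc1 | starting material
7 | (2E)-3-[3,4-bis(benzyloxy)-5-methoxyphenyl]prop-2-enal | COc1cc(/C=C/C=O)cc(OCc2ccccc2)c1OCc1ccccc1 | intermediate
8 | (1E,3E)-1,4-bis[3,4-bis(benzyloxy)-5-methoxyphenyl]buta-1,3-diene | COc1cc(/C=C/C=C/c2cc(OC)c(OCc3ccccc3)c(OCc3ccccc3)c2)cc(OCc2ccccc2)c1OCc1ccccc1 | intermediate
9 | maleic anhydride (furan-2,5-dione) | O=C1OC(=O)C=C1 | starting material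
10 | (3aR,4R,7S,7aS)-4,7-bis[3,4-bis(benzyloxy)-5-methoxyphenyl]-3a,4,7,7a-tetrahydro-2-benzofuran-1,3-dione (all-cis, meso) | [C@H]1(c2cc(OC)c(OCc3ccccc3)c(OCc3ccccc3)c2)C=C[C@@H](c2cc(OC)c(OCc3ccccc3)c(OCc3ccccc3)c2)[C@H]2C(=O)OC(=O)[C@@H]12 | intermediate
11 | [(1S,2R,3R,6S)-3,6-bis[3,4-bis(benzyloxy)-5-methoxyphenyl]cyclohex-4-ene-1,2-diyl]dimethanol (all-cis, meso) | [C@H]1(c2cc(OC)c(OCc3ccccc3)c(OCc3ccccc3)c2)C=C[C@@H](c2cc(OC)c(OCc3ccccc3)c(OCc3ccccc3)c2)[C@@H](CO)[C@H]1CO | intermediate
12 | [(1S,2R,3R,6S)-3,6-bis[3,4-bis(benzyloxy)-5-methoxyphenyl]cyclohex-4-ene-1,2-diyl]bis(methylene) dimethanesulfonate (all-cis, meso) | [C@H]1(c2cc(OC)c(OCc3ccccc3)c(OCc3ccccc3)c2)C=C[C@@H](c2cc(OC)c(OCc3ccccc3)c(OCc3ccccc3)c2)[C@@H](COS(C)(=O)=O)[C@H]1COS(C)(=O)=O | intermediate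
13 | (3R,4S,5R,6S)-3,6-bis[3,4-bis(benzyloxy)-5-methoxyphenyl]-4,5-dimethylcyclohex-1-ene (all-cis, meso) | [C@H]1(c2cc(OC)c(OCc3ccccc3)c(OCc3ccccc3)c2)C=C[C@@H](c2cc(OC)c(OCc3ccccc3)c(OCc3ccccc3)c2)[C@@H](C)[C@H]1C | intermediate
14 | (1S,2R,3R,4S,5R,6S)-3,6-bis[3,4-bis(benzyloxy)-5-methoxyphenyl]-4,5-dimethylcyclohexane-1,2-diol (hydroxyls trans to the four other substituents, meso; not isolated) | [C@H]1(c2cc(OC)c(OCc3ccccc3)c(OCc3ccccc3)c2)[C@H](O)[C@H](O)[C@@H](c2cc(OC)c(OCc3ccccc3)c(OCc3ccccc3)c2)[C@@H](C)[C@H]1C | intermediate
15 | (2S,3R,4S,5R)-2,5-bis[3,4-bis(benzyloxy)-5-methoxyphenyl]-3,4-dimethylhexanedial (meso) | O=C[C@H](c1cc(OC)c(OCc2ccccc2)c(OCc2ccccc2)c1)[C@H](C)[C@H](C)[C@H](c1cc(OC)c(OCc2ccccc2)c(OCc2ccccc2)c1)C=O | intermediate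
16 | 5,5'-[(2R,3S)-2,3-dimethylbutane-1,4-diyl]bis[1,2-bis(benzyloxy)-3-methoxybenzene] (meso) | COc1cc(C[C@@H](C)[C@@H](C)Cc2cc(OC)c(OCc3ccccc3)c(OCc3ccccc3)c2)cc(OCc2ccccc2)c1OCc1ccccc1 | intermediate
17 | 5,5'-[(2R,3S)-2,3-dimethylbutane-1,4-diyl]bis(3-methoxybenzene-1,2-diol) (meso) | COc1cc(C[C@@H](C)[C@@H](C)Cc2cc(O)c(O)c(OC)c2)cc(O)c1O | target

## Step count and least certain steps

Total step count: 12. Longest linear sequence: 11 steps (steps 1, 2, 3, 5, 6, 7, 8, 9, 10, 11, 12); step 4 is a one-step branch from 3.

Step 6 (key step). The cycloaddition may be outrun by radical alternating copolymerisation of the electron-rich diene with the anhydride, or may stall because the doubly aryl-conjugated diene is reluctant to leave planarity for the s-cis conformation; hydrolytic opening of the anhydride during isolation would be a further loss. Fallback, setting out from 8: the dienophile is changed to N-phenylmaleimide (toluene, 80 °C), which keeps the cis-locked Z geometry and should give the chromatography-stable imide adduct (3aR,4R,7S,7aS)-4,7-bis(Ar)-2-phenyl-3a,4,7,7a-tetrahydro-1H-isoindole-1,3(2H)-dione F1. NaBH4 in aqueous 2-propanol should open one imide carbonyl reductively to the racemic hydroxy anilide (1R,2R,5S,6S)-2,5-bis(Ar)-6-(hydroxymethyl)-N-phenylcyclohex-3-ene-1-carboxamide F2. Warming in acetic acid should close the racemic cis-fused lactone (3aS,4S,7R,7aR)-4,7-bis(Ar)-3a,4,7,7a-tetrahydro-2-benzofuran-1(3H)-one F3 with loss of aniline, and LiAlH4 reduction of F3 rejoins the route at 11.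

Step 11. β-Hydride elimination from the secondary benzylic alkyl–rhodium hydride may compete with C–H reductive elimination; this would form a C7=C8 olefin whose later hydrogenation would scramble C8. The second decarbonylation may also lag, and the enolisable dialdehyde may undergo aldol self-condensation at 110 °C. Fallback, setting out from 15: oxidation with NaClO2/NaH2PO4/2-methylbut-2-ene (Pinnick) to the diacid (2S,3R,4S,5R)-2,5-bis(Ar)-3,4-dimethylhexanedioic acid F4, then twofold photocatalytic hydrodecarboxylation (9-mesityl-10-methylacridinium tetrafluoroborate, PhSSPh, 2,6-lutidine, CF3CH2OH, blue light). Each benzylic C7 radical takes a hydrogen atom from thiophenol, so no olefin can form; the sequence rejoins the route at 16.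

Step 10. Osmylation of the ring alkene, flanked by two aryl-bearing carbons, may be slow, and in the aqueous oxidising medium the α-aryl dialdehyde may hydrate, over-oxidise or cyclise by intramolecular aldol addition. Fallback, setting out from 13: ozonolysis in CH2Cl2/pyridine at −78 °C with a metered, stoichiometric charge of O3 (the isolated alkene reacts far faster than the alkoxy arenes), then Me2S. This is a cycloaddition–cycloreversion pathway that needs neither 14 nor water and rejoins the route at 15; it makes no new compound (F0).

Step 9. Hydride may attack at sulfur instead of carbon and regenerate an alkoxide, which would then displace the neighbouring cis mesylate and close a tetrahydrofuran ring; the β-branched, crowded primary carbons slow the desired SN2 path. Fallback, setting out from 11: I2, PPh3 and imidazole give the diiodide (3R,4R,5S,6S)-3,6-bis(Ar)-4,5-bis(iodomethyl)cyclohex-1-ene F5, and radical deiodination with (Me3Si)3SiH/AIBN (toluene, 80 °C), which is insensitive to steric hindrance, rejoins the route at 13.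

Step 3. ZnI2 may ionise the electron-rich benzylic alcohol faster than phosphite captures it, leading to Friedel–Crafts self-alkylation instead of C–P bond formation. Fallback, setting out from 4: PBr3 (CH2Cl2, 0 °C) gives the bromide 1,2-bis(benzyloxy)-5-(bromomethyl)-3-methoxybenzene F6, and heating it in neat P(OEt)3 at 130 °C (Michaelis–Arbuzov) rejoins the route at 5.

## Further compounds

F1 | step 6 | (3aR,4R,7S,7aS)-4,7-bis[3,4-bis(benzyloxy)-5-methoxyphenyl]-2-phenyl-3a,4,7,7a-tetrahydro-1H-isoindole-1,3(2H)-dione (all-cis, meso) | [C@H]1(c2cc(OC)c(OCc3ccccc3)c(OCc3ccccc3)c2)C=C[C@@H](c2cc(OC)c(OCc3ccccc3)c(OCc3ccccc3)c2)[C@H]2C(=O)N(c3ccccc3)C(=O)[C@@H]12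
F2 | step 6 | (1R,2R,5S,6S)-2,5-bis[3,4-bis(benzyloxy)-5-methoxyphenyl]-6-(hydroxymethyl)-N-phenylcyclohex-3-ene-1-carboxamide (all-cis, racemic; one enantiomer drawn) | [C@H]1(c2cc(OC)c(OCc3ccccc3)c(OCc3ccccc3)c2)C=C[C@@H](c2cc(OC)c(OCc3ccccc3)c(OCc3ccccc3)c2)[C@@H](C(=O)Nc2ccccc2)[C@H]1CO
F3 | step 6 | (3aS,4S,7R,7aR)-4,7-bis[3,4-bis(benzyloxy)-5-methoxyphenyl]-3a,4,7,7a-tetrahydro-2-benzofuran-1(3H)-one (all-cis, racemic; one enantiomer drawn) | [C@H]1(c2cc(OC)c(OCc3ccccc3)c(OCc3ccccc3)c2)C=C[C@@H](c2cc(OC)c(OCc3ccccc3)c(OCc3ccccc3)c2)[C@H]2C(=O)OC[C@@H]12
F4 | step 11 | (2S,3R,4S,5R)-2,5-bis[3,4-bis(benzyloxy)-5-methoxyphenyl]-3,4-dimethylhexanedioic acid (meso) | OC(=O)[C@H](c1cc(OC)c(OCc2ccccc2)c(OCc2ccccc2)c1)[C@H](C)[C@H](C)[C@H](c1cc(OC)c(OCc2ccccc2)c(OCc2ccccc2)c1)C(O)=O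
F0 | step 10 | none | none
F5 | step 9 | (3R,4R,5S,6S)-3,6-bis[3,4-bis(benzyloxy)-5-methoxyphenyl]-4,5-bis(iodomethyl)cyclohex-1-ene (all-cis, meso) | [C@H]1(c2cc(OC)c(OCc3ccccc3)c(OCc3ccccc3)c2)C=C[C@@H](c2cc(OC)c(OCc3ccccc3)c(OCc3ccccc3)c2)[C@@H](CI)[C@H]1CI
F6 | step 3 | 1,2-bis(benzyloxy)-5-(bromomethyl)-3-methoxybenzene | COc1cc(CBr)cc(OCc2ccccc2)c1OCc1ccccc1
A1 | alternative 1 | 5,5'-[(2R,3S)-2,3-dimethylbutane-1,4-diyl]bis(cyclohexane-1,3-dione) (meso) | O=C1CC(C[C@@H](C)[C@@H](C)CC2CC(=O)CC(=O)C2)CC(=O)C1
A2 | alternative 1 | (3E,6R,7S,9E)-6,7-dimethyldodeca-3,9-diene-2,11-dione (meso) | CC(=O)/C=C/C[C@@H](C)[C@@H](C)C/C=C/C(C)=O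
A3 | alternative 1 | dimethyl malonate | COC(=O)CC(=O)OC
A4 | alternative 2 | meso-1,4-bis(7-methoxy-1,3-benzodioxol-5-yl)-2,3-bis[(4,4,5,5-tetramethyl-1,3,2-dioxaborolan-2-yl)methyl]butane | COc1cc(C[C@@H](CB2OC(C)(C)C(C)(C)O2)[C@@H](CB2OC(C)(C)C(C)(C)O2)Cc2cc(OC)c3OCOc3c2)cc2OCOc12
A5 | alternative 2 | meso-1,4-bis(7-methoxy-1,3-benzodioxol-5-yl)-2,3-bis(4,4,5,5-tetramethyl-1,3,2-dioxaborolan-2-yl)butane | COc1cc(C[C@@H](B2OC(C)(C)C(C)(C)O2)[C@@H](B2OC(C)(C)C(C)(C)O2)Cc2cc(OC)c3OCOc3c2)cc2OCOc12
A6 | alternative 2 | bromochloromethane | ClCBr
A7 | alternative 3 | 5,5'-[(2R,3S)-2,3-dimethylbutane-1,4-diyl]bis[1,2-bis(benzyloxy)-3-methoxybenzene] (meso; identical with 16) | COc1cc(C[C@@H](C)[C@@H](C)Cc2cc(OC)c(OCc3ccccc3)c(OCc3ccccc3)c2)cc(OCc2ccccc2)c1OCc1ccccc1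
A8 | alternative 3 | meso-1,4-bis(iodozincio)-2,3-dimethylbutane | I[Zn]C[C@@H](C)[C@@H](C)C[Zn]I
A9 | alternative 3 | 1,2-bis(benzyloxy)-5-bromo-3-methoxybenzene | COc1cc(Br)cc(OCc2ccccc2)c1OCc1ccccc1
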